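The runs were computed for substances that don't exist, and the scatter is random.

0.7% of over-reaction product at 25.0 s in Tuesday's run, read with a scatter of 0.5 percentage points: what can so small a reading carry?

| flask | starting material | activator | remark | time |
|---|---|---|---|---|
| Tuesday's | 0.0011 M | 1.1 mM | run made earlier |  |
| zeta | 0.0010 M | 1.10 mM |  | 2.0 min |
| delta | 2.5 × 10⁻⁴ M | 0.600 mM |  | 6.0 min |

Tuesday's run (percent of the starting material charged)

| time / s | ring / % | open dimer / % | over-reaction product / % |
|---|---|---|---|
| 10.0 | 1.6 | 1.5 | 0 |
| 15.0 | 3.3 | 2.5 | 0.2 |
| 20.0 | 5.4 | 3.7 | 0 |
| 25.0 | 7.7 | 5.4 | 0.7 |

(standard deviation of a reading: 0.5 percentage points)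

- percent here means starting material units held: one open dimer counts as two

1. which one finishes higher in share of ring in all that became ring or open dimer or over-reaction product ("neither" within 2 percentage points) (zeta / delta / neither)
2. share of ring in all that became ring or open dimer or over-reaction product, zeta
3. share of ring in all that became ring or open dimer or over-reaction product, delta

What makes over-reaction product? It shows up in Tuesday's run after ring has built up, so I assume a first-order step from ring.

How fast is that step? Taking Tuesday's ring as a straight rise from zero to 7.7%, I divide the product by half that amount times 25.0 s, which gives 0.00727 s⁻¹.

And you trust that figure? Only for its order of magnitude, which is why I work in logarithms. The decade time (decimal reduction time) is 2.3 over that constant, 5.27 min, the time in which ring left to itself falls by one power of ten.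

What does it say of the two flasks? Zeta's 2.0 min is 0.380 decades for the oldest ring, and delta's 6.0 min is 1.14.

But delta is dilute, so it should make less open dimer. Is that not worth more? In Tuesday's last reading, open dimer costs ring 0.231 decades of the ring-and-dimer total. Delta's extra time costs 0.759 decades, more than that. Ring made midway sees half of this, 0.380 decades, which is still more. My answer is zeta ahead.

The forecast says delta, with 63% for zeta and 88% for delta, on the ground “Dilution favours delta”. On the direction we part.

Zeta gives 22.2% and delta 3.29%, so zeta finishes higher.

    starting material + activated form → open dimer (k = 8.40 M⁻¹ s⁻¹)
    ring → over-reaction product (k = 0.0240 s⁻¹)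
    starting material + activator → activated form (k = 19.0 M⁻¹ s⁻¹)
    activated form → ring (k = 0.0260 s⁻¹)

In zeta, the half-life of ring by the step to over-reaction product alone is 0.48 min, shorter than that flask's 2.0 min. Now the decade time once more, still the rough figure read from Tuesday's run and not a constant of the flask, on delta's own flask read earlier at 2.5 min: from there to 6.0 min it counts 0.664 decades for ring left to itself, while delta at that reading holds 10.7% of activated form. The ring share in delta goes from 22.8% at that reading to 3.29% at the end, a fall of 0.841 decades.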